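**Retrosynthetic overview**
1. The C15–O ester bond is made last, from 15-hydroxyeudesma-3,11(13)-dien-12-oic acid and (Z)-p-coumaric acid, which comes from the cheap E acid by light.
2. The acrylic acid comes from a C7 malonate (saponification, decarboxylative methylenation). The C15 alcohol comes from the C3=C4 enal.
3. Both carbocycles come from one acyclic enal/aldehyde/1,1-disubstituted alkene in a single operation. H-atom transfer gives the C10 radical, C5–C10 closes ring B, then the enolate closes ring A at C3–C4 (aldol).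
4. The acyclic precursor comes from two two-carbon Wittig homologations placed around an organocatalytic malonate Michael addition. That addition sets C7, the only stereocentre carried into the cyclisation.
5. The C8 backbone comes from a ruthenium-catalysed coupling of pent-4-yn-1-ol with allyl alcohol.

Assumption: positions are given in eudesmane numbering (C10 quaternary carbon, C5 ring-fusion CH, C7 side-chain carbon, C15 oxymethylene), and the SMILES is read as (5R,7R,10R) with a Z cinnamate.

**Step 1**
Reactants: 1 pent-4-yn-1-ol; 2 prop-2-en-1-ol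
Product: 3 7-hydroxy-4-methylideneheptanal
Conditions: CpRuCl(cod) (5 mol %), NH4PF6 (10 mol %), 2 (3 equiv), DMF–H2O, 100 °C
Reagents that add atoms: none
Why: In this ruthenium-catalysed Alder-ene-type alkyne/allyl alcohol coupling, the ruthenacyclopentene joins the substituted alkyne carbon to the alkene terminus and β-hydride elimination at the carbinol carbon gives an enol that tautomerises, so the branched 1,1-disubstituted alkene and the aldehyde arise together with the remote hydroxyl tolerated and no stereocentre formed.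

**Step 2**
Reactants: 3 7-hydroxy-4-methylideneheptanal; 4 2-(triphenyl-λ5-phosphanylidene)acetaldehyde
Product: 5 (2E)-9-hydroxy-6-methylidenenon-2-enal
Conditions: 4 (1.05 equiv), PhMe, 80 °C
Reagents that add atoms: none
Why: The Wittig olefination with the stabilised formyl ylide is E-selective and stops after one homologation because the enal product reacts far more slowly than the saturated aldehyde, while the alcohol and the alkene are inert.

**Step 3**
Reactants: 5 (2E)-9-hydroxy-6-methylidenenon-2-enal; 6 dimethyl propanedioate; 4 2-(triphenyl-λ5-phosphanylidene)acetaldehyde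
Product: 8 dimethyl 2-[(2E,5R)-11-hydroxy-8-methylidene-1-oxoundec-2-en-5-yl]propanedioate, via Michael adduct aldehyde 7 (not isolated)
Conditions: (S)-2-[diphenyl(trimethylsilyloxy)methyl]pyrrolidine (10 mol %), PhCO2H (10 mol %), 6 (0.95 equiv), EtOH, 0 °C to rt; then 4 (1.2 equiv), rt
Reagents that add atoms: none
Why: In this iminium-ion organocatalysis (Jørgensen–Hayashi Michael addition), the E,s-trans iminium ion of 5 has one face blocked by the CPh2(OSiMe3) group, so malonate attacks C7 from the open face and sets (7R), and with 6 as the limiting reagent aldehyde 7 can be homologated in the same flask by an E-selective Wittig reaction without a second Michael addition.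

**Step 4**
Reactants: 8 dimethyl 2-[(2E,5R)-11-hydroxy-8-methylidene-1-oxoundec-2-en-5-yl]propanedioate
Product: 9 dimethyl 2-[(2E,5R)-8-methylidene-1,11-dioxoundec-2-en-5-yl]propanedioate
Conditions: TEMPO (10 mol %), PhI(OAc)2 (1.1 equiv), CH2Cl2, rt
Reagents that add atoms: none
Why: The oxoammonium (TEMPO/PhI(OAc)2) oxidation stops at the aldehyde and leaves the enal, the alkene and the malonate untouched, and C7 carries no acidic hydrogen so it cannot epimerise.

**Step 5** (both rings form here)
Reactants: 9 dimethyl 2-[(2E,5R)-8-methylidene-1,11-dioxoundec-2-en-5-yl]propanedioate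
Product: 11 dimethyl 2-[(2R,4aS,8aR)-8-formyl-4a-methyl-1,2,3,4,4a,5,6,8a-octahydronaphthalen-2-yl]propanedioate, via bicyclic aldol 10 (not isolated)
Conditions: Fe(acac)3 (30 mol %), PhSiH3 (2.5 equiv), EtOH (0.01 M), 40 °C; short SiO2 plug, then p-TsOH·H2O (10 mol %), PhMe, 50 °C
Reagents that add atoms: none
Why: In this radical–polar crossover MHAT/Giese/aldol bicyclisation, an iron hydride delivers H to the =CH2 of the electron-rich alkene to give the C10 tertiary radical, which closes ring B by 6-exo addition to the enal through a chair (C7 malonate and enal chain equatorial, the longer C1–C3 arm in the less crowded pseudo-equatorial site and the new methyl pseudo-axial, so 5α-H and 10β-CH3 are set trans and both relative to C7), divalent iron reduces the α-formyl radical to the trivalent iron enolate, which closes ring A by aldol addition to the C3 aldehyde, and acid dehydration erases the C3/C4 centres, leaving the cis-fused C10 epimer as the expected minor product, removed on silica.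

**Step 6**
Reactants: 11 dimethyl 2-[(2R,4aS,8aR)-8-formyl-4a-methyl-1,2,3,4,4a,5,6,8a-octahydronaphthalen-2-yl]propanedioate
Product: 12 dimethyl 2-[(2R,4aS,8aR)-8-(hydroxymethyl)-4a-methyl-1,2,3,4,4a,5,6,8a-octahydronaphthalen-2-yl]propanedioate
Conditions: NaBH4, CeCl3·7H2O, MeOH, −20 °C
Reagents that add atoms: none
Why: In the Luche reduction the cerium-modified borohydride adds 1,2 to the enal only, leaving the malonate esters, the ring alkene and all three stereocentres untouched.

**Step 7**
Reactants: 12 dimethyl 2-[(2R,4aS,8aR)-8-(hydroxymethyl)-4a-methyl-1,2,3,4,4a,5,6,8a-octahydronaphthalen-2-yl]propanedioate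
Product: 14 2-[(2R,4aR,8aR)-8-(hydroxymethyl)-4a-methyl-1,2,3,4,4a,5,6,8a-octahydronaphthalen-2-yl]prop-2-enoic acid, via malonic diacid 13 (not isolated)
Conditions: KOH (6 equiv), MeOH–H2O, 50 °C; HCl to pH 2; then Et2NH (2.5 equiv), 37 % aq. HCHO (5 equiv), 0 to 70 °C
Reagents that add atoms: formaldehyde C=O; potassium hydroxide [K+].[OH-]
Why: Saponification is followed by the Mannich-type decarboxylative methylenation of a malonic acid, in which the diacid adds to the iminium ion from Et2NH and HCHO and the Mannich base loses CO2 and Et2NH to give the α-substituted acrylic acid without touching any stereocentre (the 4a descriptor changes only through ligand ranking).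

**Step 8**
Reactants: 15 (2E)-3-(4-hydroxyphenyl)prop-2-enoic acid
Product: 16 (2Z)-3-(4-hydroxyphenyl)prop-2-enoic acid
Conditions: hν (310 nm), MeOH, N2, rt; SiO2 in the dark, E acid recycled
Reagents that add atoms: none
Why: Direct E-to-Z photoisomerisation of a cinnamic acid reaches a photostationary mixture from which the Z acid is separated and the E acid is irradiated again.

**Step 9**
Reactants: 14 2-[(2R,4aR,8aR)-8-(hydroxymethyl)-4a-methyl-1,2,3,4,4a,5,6,8a-octahydronaphthalen-2-yl]prop-2-enoic acid; 16 (2Z)-3-(4-hydroxyphenyl)prop-2-enoic acid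
Product: 17 2-[(2R,4aR,8aR)-8-({[(2Z)-3-(4-hydroxyphenyl)prop-2-enoyl]oxy}methyl)-4a-methyl-1,2,3,4,4a,5,6,8a-octahydronaphthalen-2-yl]prop-2-enoic acid
Conditions: 16 (5 equiv), PPh3 (1.5 equiv), DIAD (1.5 equiv), THF, 0 °C, dark, slow addition of 14
Reagents that add atoms: none
Why: The Mitsunobu esterification activates only the primary allylic alcohol of 14 as its alkoxyphosphonium salt, so the ester formed reflects the carboxylate present in large excess (16), the carboxylic acid outcompetes the free phenol by about six pKa units, displacement at primary C15 involves no stereocentre, and 0 °C in the dark keeps the Z alkene.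

**Compound list**
1 | pent-4-yn-1-ol | C#CCCCO | starting material
2 | prop-2-en-1-ol | C=CCO | starting material
3 | 7-hydroxy-4-methylideneheptanal | O=CCCC(=C)CCCO | intermediate
4 | 2-(triphenyl-λ5-phosphanylidene)acetaldehyde | O=CC=P(c1ccccc1)(c1ccccc1)c1ccccc1 | starting material
5 | (2E)-9-hydroxy-6-methylidenenon-2-enal | O=C/C=C/CCC(=C)CCCO | intermediate
6 | dimethyl propanedioate | COC(=O)CC(=O)OC | starting material
7 | dimethyl 2-[(3R)-9-hydroxy-6-methylidene-1-oxononan-3-yl]propanedioate (not isolated) | COC(=O)C(C(=O)OC)[C@@H](CC=O)CCC(=C)CCCO | intermediate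
8 | dimethyl 2-[(2E,5R)-11-hydroxy-8-methylidene-1-oxoundec-2-en-5-yl]propanedioate | COC(=O)C(C(=O)OC)[C@@H](C/C=C/C=O)CCC(=C)CCCO | intermediate
9 | dimethyl 2-[(2E,5R)-8-methylidene-1,11-dioxoundec-2-en-5-yl]propanedioate | COC(=O)C(C(=O)OC)[C@@H](C/C=C/C=O)CCC(=C)CCC=O | intermediate
10 | dimethyl 2-[(2R,4aS,8aS)-8-formyl-7-hydroxy-4a-methyldecahydronaphthalen-2-yl]propanedioate, trans-fused, epimer mixture at the carbinol and formyl carbons (not isolated) | COC(=O)C(C(=O)OC)[C@@H]1CC[C@@]2(C)CCC(O)C(C=O)[C@@H]2C1 | intermediate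
11 | dimethyl 2-[(2R,4aS,8aR)-8-formyl-4a-methyl-1,2,3,4,4a,5,6,8a-octahydronaphthalen-2-yl]propanedioate (5α-H, 7β side chain, 10β-CH3) | COC(=O)C(C(=O)OC)[C@@H]1CC[C@@]2(C)CCC=C(C=O)[C@@H]2C1 | intermediate
12 | dimethyl 2-[(2R,4aS,8aR)-8-(hydroxymethyl)-4a-methyl-1,2,3,4,4a,5,6,8a-octahydronaphthalen-2-yl]propanedioate | COC(=O)C(C(=O)OC)[C@@H]1CC[C@@]2(C)CCC=C(CO)[C@@H]2C1 | intermediate
13 | 2-[(2R,4aS,8aR)-8-(hydroxymethyl)-4a-methyl-1,2,3,4,4a,5,6,8a-octahydronaphthalen-2-yl]propanedioic acid (not isolated) | OC(=O)C(C(=O)O)[C@@H]1CC[C@@]2(C)CCC=C(CO)[C@@H]2C1 | intermediate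
14 | 2-[(2R,4aR,8aR)-8-(hydroxymethyl)-4a-methyl-1,2,3,4,4a,5,6,8a-octahydronaphthalen-2-yl]prop-2-enoic acid | C=C(C(=O)O)[C@@H]1CC[C@@]2(C)CCC=C(CO)[C@@H]2C1 | intermediate
15 | (2E)-3-(4-hydroxyphenyl)prop-2-enoic acid | OC(=O)/C=C/c1ccc(O)cc1 | starting material
16 | (2Z)-3-(4-hydroxyphenyl)prop-2-enoic acid | OC(=O)/C=C\c1ccc(O)cc1 | intermediate
17 | 2-[(2R,4aR,8aR)-8-({[(2Z)-3-(4-hydroxyphenyl)prop-2-enoyl]oxy}methyl)-4a-methyl-1,2,3,4,4a,5,6,8a-octahydronaphthalen-2-yl]prop-2-enoic acid | C=C(C(=O)O)[C@@H]1CC[C@@]2(C)CCC=C(COC(=O)/C=C\c3ccc(O)cc3)[C@@H]2C1 | target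

**Total step count:** 9. **Longest linear sequence:** 8 (steps 1–7 and 9).

**Three steps most likely to fail**

**Step 5.** The acyclic C10 radical tells its methyl from its CH2CH2CHO arm only weakly, so the cis-fused C10 epimer could approach parity. The iron enolate may also be protonated before the aldol, and 1,5-hydrogen transfer from the malonate C–H can compete.

The fallback sets out from 4 and 6 and comes back at 12. It still closes both rings at once, but pericyclically, so C5 and C10 are tied together by a suprafacial addition.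
- Commercial 4-methylpent-4-enal and 4 give (2E)-6-methylhepta-2,6-dienal F1.
- The catalyst of step 3 adds 6 to give dimethyl 2-[(3R)-6-methyl-1-oxohept-6-en-3-yl]propanedioate F2.
- A Wittig reaction with 2-bromo-2-(triphenyl-λ5-phosphanylidene)acetaldehyde gives dimethyl 2-[(2Z,5R)-2-bromo-8-methyl-1-oxonona-2,8-dien-5-yl]propanedioate F3.
- Stille coupling with Bu3SnCH2OH under Pd(PPh3)4 gives dimethyl 2-[(2E,5R)-2-(hydroxymethyl)-8-methyl-1-oxonona-2,8-dien-5-yl]propanedioate F4.
- Excess Ph3P=CH2 gives dimethyl 2-[(3Z,6R)-3-(hydroxymethyl)-9-methyldeca-1,3,9-trien-6-yl]propanedioate F5.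
- Heating F5 (PhMe, BHT, sealed tube, 190 °C) effects an intramolecular Diels–Alder reaction. The chair-like tether holds the malonate equatorial and the methyl on the dienophile disfavours the cis-fused transition state, so the product is 12.

**Step 9.** The acrylic acid of 14 can compete as the carboxylate partner and give self-esters. PPh3 may also erode the Z geometry.

The fallback sets out from 14 and comes back at 17.
- The carboxylate is alkylated with phenacyl bromide (Et3N, DMF) to give 2-oxo-2-phenylethyl 2-[(2R,4aR,8aR)-8-(hydroxymethyl)-4a-methyl-1,2,3,4,4a,5,6,8a-octahydronaphthalen-2-yl]prop-2-enoate F6.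
- Mitsunobu esterification with only 1.2 equiv of 16 gives 2-oxo-2-phenylethyl 2-[(2R,4aR,8aR)-8-({[(2Z)-3-(4-hydroxyphenyl)prop-2-enoyl]oxy}methyl)-4a-methyl-1,2,3,4,4a,5,6,8a-octahydronaphthalen-2-yl]prop-2-enoate F7.
- Zn in AcOH at rt removes the phenacyl group to give 17.

**Step 1.** The branched/linear ratio may be poor, and the alkynol may chelate or cycloisomerise on ruthenium.

The fallback sets out from 1 and comes back at 3.
- Markovnikov hydroiodination (NaI, Me3SiCl, H2O, MeCN) gives 4-iodopent-4-en-1-ol F8.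
- Negishi coupling with BrZnCH2CH2CO2Et under Pd(PPh3)4 gives ethyl 7-hydroxy-4-methylideneheptanoate F9.
- i-Bu2AlH (2.2 equiv, CH2Cl2, −78 °C) reduces the ester to aldehyde 3.

**Further compounds**
F1 | step 5 | (2E)-6-methylhepta-2,6-dienal | C=C(C)CC/C=C/C=O
F2 | step 5 | dimethyl 2-[(3R)-6-methyl-1-oxohept-6-en-3-yl]propanedioate | COC(=O)C(C(=O)OC)[C@@H](CC=O)CCC(C)=C
F3 | step 5 | dimethyl 2-[(2Z,5R)-2-bromo-8-methyl-1-oxonona-2,8-dien-5-yl]propanedioate | COC(=O)C(C(=O)OC)[C@@H](C/C=C(/C=O)Br)CCC(C)=C
F4 | step 5 | dimethyl 2-[(2E,5R)-2-(hydroxymethyl)-8-methyl-1-oxonona-2,8-dien-5-yl]propanedioate | COC(=O)C(C(=O)OC)[C@@H](C/C=C(/C=O)CO)CCC(C)=C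
F5 | step 5 | dimethyl 2-[(3Z,6R)-3-(hydroxymethyl)-9-methyldeca-1,3,9-trien-6-yl]propanedioate | COC(=O)C(C(=O)OC)[C@@H](C/C=C(/C=C)CO)CCC(C)=C
F6 | step 9 | 2-oxo-2-phenylethyl 2-[(2R,4aR,8aR)-8-(hydroxymethyl)-4a-methyl-1,2,3,4,4a,5,6,8a-octahydronaphthalen-2-yl]prop-2-enoate | C=C(C(=O)OCC(=O)c3ccccc3)[C@@H]1CC[C@@]2(C)CCC=C(CO)[C@@H]2C1
F7 | step 9 | 2-oxo-2-phenylethyl 2-[(2R,4aR,8aR)-8-({[(2Z)-3-(4-hydroxyphenyl)prop-2-enoyl]oxy}methyl)-4a-methyl-1,2,3,4,4a,5,6,8a-octahydronaphthalen-2-yl]prop-2-enoate | C=C(C(=O)OCC(=O)c3ccccc3)[C@@H]1CC[C@@]2(C)CCC=C(COC(=O)/C=C\c4ccc(O)cc4)[C@@H]2C1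
F8 | step 1 | 4-iodopent-4-en-1-ol | C=C(I)CCCO
F9 | step 1 | ethyl 7-hydroxy-4-methylideneheptanoate | CCOC(=O)CCC(=C)CCCO
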